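The flavonol is cut across ring C at the C2–C3 bond and the C3–O bond. The 3-hydroxyl beside the aryl-bearing C2 is read as the carbonyl oxygen of an aroyl ester on the ortho phenol (ester carbon = C2, phenol oxygen = O1), folded onto a carbene at C3 that comes from a diazoketone on ring A. One dirhodium-catalysed operation should thus forge both bonds, close ring C and install the 3-OH. Because ring A of the precursor is symmetric, both phenols flanking the diazoacetyl group carry the same 3-acetoxy-4-methoxybenzoyl group; the surplus C5 ester and the acetates fall in one final methanolysis.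

Key step: step 7

Remark: 1-(2,6-dihydroxy-4-methoxyphenyl)ethanone is taken as a purchasable starting material; the target is achiral, and the racemic epoxide that passes through the key step leaves no stereocentre behind.

Step 1
Reactants: 1 3-hydroxy-4-methoxybenzoic acid
Product: 2 3-acetoxy-4-methoxybenzoic acid
Conditions: Ac2O (1.5 equiv), pyridine, 0 °C to rt; then H2O, dilute HCl work-up
Reagents that add atoms: acetic anhydride, CC(=O)OC(C)=O
Why: Pyridine-promoted O-acetylation of the phenol, with any mixed anhydride at the carboxyl group hydrolysed on aqueous work-up, should leave only the aryl acetate.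

Step 2
Reactants: 2 3-acetoxy-4-methoxybenzoic acid
Product: 3 3-acetoxy-4-methoxybenzoyl chloride
Conditions: (COCl)2 (1.3 equiv), DMF (cat.), CH2Cl2, 0 °C to rt; evaporate, use crude
Reagents that add atoms: oxalyl chloride, O=C(Cl)C(=O)Cl
Why: Vilsmeier-type activation of the acid with oxalyl chloride and catalytic DMF gives the acyl chloride under neutral conditions that do not touch the aryl acetate.

Step 3
Reactants: 4 1-(2,6-dihydroxy-4-methoxyphenyl)ethanone; 5 1-bromo-3-methylbut-2-ene (prenyl bromide, 2.2 equiv)
Product: 6 1-[2,6-dihydroxy-4-methoxy-3,5-bis(3-methylbut-2-enyl)phenyl]ethanone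
Conditions: 10% aq. KOH, 0 °C to rt, N2; acidify, chromatograph
Reagents that add atoms: none
Why: In aqueous alkali the acylresorcinol dianion undergoes phenoxide C-alkylation ortho to one oxido group and para to the other, and since C3 and C5 are the only open ring positions double C-prenylation can only give the symmetrical product, with O-prenyl ethers as separable side products.

Step 4
Reactants: 6 1-[2,6-dihydroxy-4-methoxy-3,5-bis(3-methylbut-2-enyl)phenyl]ethanone
Product: 7 1-[2,6-bis(tert-butyldimethylsilyloxy)-4-methoxy-3,5-bis(3-methylbut-2-enyl)phenyl]ethanone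
Conditions: TBSCl (3 equiv), imidazole (6 equiv), DMAP (cat.), DMF, 50 °C
Reagents that add atoms: tert-butyldimethylsilyl chloride, CC(C)(C)[Si](C)(C)Cl
Why: Imidazole-promoted silylation masks both phenols, which would otherwise consume base and close a trifluoromethyl chromanone during the diazo transfer, as fluoride-labile ethers that can later be removed without acid.

Step 5
Reactants: 7 1-[2,6-bis(tert-butyldimethylsilyloxy)-4-methoxy-3,5-bis(3-methylbut-2-enyl)phenyl]ethanone
Product: 9 1-[2,6-bis(tert-butyldimethylsilyloxy)-4-methoxy-3,5-bis(3-methylbut-2-enyl)phenyl]-2-diazoethanone, via trifluoroacetyl diketone 8 (not isolated)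
Conditions: LiN(SiMe3)2 (1.1 equiv), THF, −78 °C; CF3CO2CH2CF3 (1.2 equiv), −78 °C; dilute HCl work-up; then 4-AcNHC6H4SO2N3 (1.5 equiv), Et3N (1.5 equiv), H2O (1 equiv), MeCN, rt
Reagents that add atoms: 4-acetamidobenzenesulfonyl azide, CC(=O)Nc1ccc(cc1)S(=O)(=O)N=[N+]=[N-] (the N2 unit of 9); 2,2,2-trifluoroethyl trifluoroacetate, O=C(OCC(F)(F)F)C(F)(F)F (the CF3CO group of 8 only)
Why: Detrifluoroacetylative diazo transfer: the kinetic lithium enolate of the methyl ketone is C-trifluoroacetylated to the activated 1,3-diketone 8, which accepts the diazo group from the sulfonyl azide and sheds the trifluoroacetyl group as the N-acyl sulfonamide, while aryl silyl ethers and prenyl groups are inert.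

Step 6
Reactants: 9 1-[2,6-bis(tert-butyldimethylsilyloxy)-4-methoxy-3,5-bis(3-methylbut-2-enyl)phenyl]-2-diazoethanone; 3 3-acetoxy-4-methoxybenzoyl chloride (3 equiv)
Product: 11 2-(diazoacetyl)-5-methoxy-4,6-bis(3-methylbut-2-enyl)-1,3-phenylene bis(3-acetoxy-4-methoxybenzoate), via bis-phenol diazoketone 10 (not isolated)
Conditions: Bu4NF (2.1 equiv), THF, −20 °C; then 3, Et3N, DMAP (cat.), −20 °C to rt, dark
Reagents that add atoms: none
Why: Fluoride cleaves both aryl silyl ethers in the cold and the resulting tetrabutylammonium phenoxides are O-acylated in the same flask by the acyl chloride (one-pot desilylation–acylation), so the acid-sensitive ortho-hydroxy diazoketone is never isolated and the weakly nucleophilic diazo carbon cannot compete with phenoxide.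

Step 7
Reactants: 11 2-(diazoacetyl)-5-methoxy-4,6-bis(3-methylbut-2-enyl)-1,3-phenylene bis(3-acetoxy-4-methoxybenzoate)
Product: 14 2-(3-acetoxy-4-methoxyphenyl)-3-hydroxy-7-methoxy-6,8-bis(3-methylbut-2-enyl)-4-oxo-4H-chromen-5-yl 3-acetoxy-4-methoxybenzoate, via seven-membered carbonyl ylide 12 (not isolated), via flavone 2,3-epoxide 13 (not isolated)
Conditions: Rh2(OAc)4 (2 mol%), CH2Cl2, rt, slow addition of 11 (final 0.01 M); then SiO2, rt
Reagents that add atoms: none
Why: Proposed new method: Rh2(OAc)4 (a divalent-rhodium carboxylate dimer) should expel N2 from 11 to give an electrophilic carbenoid at the future C3, which is attacked by the carbonyl oxygen of either flanking aroyl ester to give the seven-membered cyclic carbonyl ylide 12; collapse of the ylide (C3 carbanion onto the oxocarbenium C2, a 4π electrocyclisation) forms the C2–C3 bond as epoxide 13, and O1-assisted opening of this epoxy acetal at C2 followed by loss of the C3 proton gives flavonol 14, the former ester C=O oxygen ending as the 3-OH. The closest known reactions are Rh2(OAc)4-catalysed carbonyl-ylide formation from diazoketones and ester carbonyl groups, closure of carbonyl ylides to oxiranes, and the acid- or silica-promoted isomerisation of flavone 2,3-epoxides to 3-hydroxyflavones. Ring C (six-membered) is closed by transannular C2–C3 bond formation inside the seven-membered ylide, that is by ring contraction to the fused oxirane–pyranone, not by direct attack of an open-chain nucleophile. The two epoxide stereocentres are necessarily cis at the ring fusion, form as a racemate and are erased on isomerisation, so 14 has none. The step needs carbonyl-oxygen capture to beat attack by the ester ether oxygen (five-membered oxonium ylide, then acyl shift to a 2-aroylcoumaranone), Wolff rearrangement and reaction at the prenyl alkenes: the carbonyl oxygen of a 4-methoxybenzoyl-type ester is the more basic lone pair and lies over the twisted diazoacetyl group in the Z ester conformation, both ortho positions carry the same ester so that no ether, silyl ether or O–H donor flanks the carbene, the prenyl alkenes are meta to it and cannot reach it, and a dirhodium carboxylate at room temperature under slow addition does not promote Wolff rearrangement or carbene dimerisation.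

Step 8
Reactants: 14 2-(3-acetoxy-4-methoxyphenyl)-3-hydroxy-7-methoxy-6,8-bis(3-methylbut-2-enyl)-4-oxo-4H-chromen-5-yl 3-acetoxy-4-methoxybenzoate
Product: 15 3,5-dihydroxy-2-(3-hydroxy-4-methoxyphenyl)-7-methoxy-6,8-bis(3-methylbut-2-enyl)-4H-chromen-4-one
Conditions: K2CO3 (4 equiv), degassed MeOH, Ar, rt; then dilute aq. HCl to pH 5
Reagents that add atoms: none
Why: Base-mediated methanolysis (transesterification) should remove the aryl acetate and the C5 aroyl ester, which leaves as methyl 3-hydroxy-4-methoxybenzoate, while methyl ethers, prenyl groups and the chromone are inert; air is excluded because flavonol anions autoxidise.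

Compound list
1 | 3-hydroxy-4-methoxybenzoic acid (isovanillic acid) | COc1ccc(C(=O)O)cc1O | starting material
2 | 3-acetoxy-4-methoxybenzoic acid | COc1ccc(C(=O)O)cc1OC(C)=O | intermediate
3 | 3-acetoxy-4-methoxybenzoyl chloride | COc1ccc(C(=O)Cl)cc1OC(C)=O | intermediate
4 | 1-(2,6-dihydroxy-4-methoxyphenyl)ethanone | CC(=O)c1c(O)cc(OC)cc1O | starting material
5 | 1-bromo-3-methylbut-2-ene (prenyl bromide) | CC(C)=CCBr | starting material
6 | 1-[2,6-dihydroxy-4-methoxy-3,5-bis(3-methylbut-2-enyl)phenyl]ethanone | CC(=O)c1c(O)c(CC=C(C)C)c(OC)c(CC=C(C)C)c1O | intermediate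
7 | 1-[2,6-bis(tert-butyldimethylsilyloxy)-4-methoxy-3,5-bis(3-methylbut-2-enyl)phenyl]ethanone | CC(=O)c1c(O[Si](C)(C)C(C)(C)C)c(CC=C(C)C)c(OC)c(CC=C(C)C)c1O[Si](C)(C)C(C)(C)C | intermediate
8 | 1-[2,6-bis(tert-butyldimethylsilyloxy)-4-methoxy-3,5-bis(3-methylbut-2-enyl)phenyl]-4,4,4-trifluorobutane-1,3-dione | O=C(CC(=O)C(F)(F)F)c1c(O[Si](C)(C)C(C)(C)C)c(CC=C(C)C)c(OC)c(CC=C(C)C)c1O[Si](C)(C)C(C)(C)C | intermediate (not isolated)
9 | 1-[2,6-bis(tert-butyldimethylsilyloxy)-4-methoxy-3,5-bis(3-methylbut-2-enyl)phenyl]-2-diazoethanone | [N-]=[N+]=CC(=O)c1c(O[Si](C)(C)C(C)(C)C)c(CC=C(C)C)c(OC)c(CC=C(C)C)c1O[Si](C)(C)C(C)(C)C | intermediate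
10 | 2-diazo-1-[2,6-dihydroxy-4-methoxy-3,5-bis(3-methylbut-2-enyl)phenyl]ethanone (present as its bis(tetrabutylammonium) phenoxide) | [N-]=[N+]=CC(=O)c1c(O)c(CC=C(C)C)c(OC)c(CC=C(C)C)c1O | intermediate (not isolated)
11 | 2-(diazoacetyl)-5-methoxy-4,6-bis(3-methylbut-2-enyl)-1,3-phenylene bis(3-acetoxy-4-methoxybenzoate) | [N-]=[N+]=CC(=O)c1c(OC(=O)c2ccc(OC)c(OC(C)=O)c2)c(CC=C(C)C)c(OC)c(CC=C(C)C)c1OC(=O)c1ccc(OC)c(OC(C)=O)c1 | intermediate
12 | 6-(3-acetoxy-4-methoxybenzoyloxy)-2-(3-acetoxy-4-methoxyphenyl)-8-methoxy-7,9-bis(3-methylbut-2-enyl)-5-oxo-5H-1,3-benzodioxepin-3-ium-4-ide (cyclic carbonyl ylide) | O=C1[CH-][O+]=C(c2ccc(OC)c(OC(C)=O)c2)Oc2c(CC=C(C)C)c(OC)c(CC=C(C)C)c(OC(=O)c3ccc(OC)c(OC(C)=O)c3)c21 | intermediate (not isolated)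
13 | 2-(3-acetoxy-4-methoxyphenyl)-2,3-epoxy-7-methoxy-6,8-bis(3-methylbut-2-enyl)-4-oxochroman-5-yl 3-acetoxy-4-methoxybenzoate (cis-fused, racemic; one enantiomer drawn) | O=C1[C@H]2O[C@@]2(c2ccc(OC)c(OC(C)=O)c2)Oc2c(CC=C(C)C)c(OC)c(CC=C(C)C)c(OC(=O)c3ccc(OC)c(OC(C)=O)c3)c21 | intermediate (not isolated)
14 | 2-(3-acetoxy-4-methoxyphenyl)-3-hydroxy-7-methoxy-6,8-bis(3-methylbut-2-enyl)-4-oxo-4H-chromen-5-yl 3-acetoxy-4-methoxybenzoate | COc1ccc(C(=O)Oc2c(CC=C(C)C)c(OC)c(CC=C(C)C)c3oc(-c4ccc(OC)c(OC(C)=O)c4)c(O)c(=O)c23)cc1OC(C)=O | intermediate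
15 | 3,5-dihydroxy-2-(3-hydroxy-4-methoxyphenyl)-7-methoxy-6,8-bis(3-methylbut-2-enyl)-4H-chromen-4-one | COc1ccc(-c2oc3c(CC=C(C)C)c(OC)c(CC=C(C)C)c(O)c3c(=O)c2O)cc1O | target

Total step count: 8. Longest linear sequence: 6 steps (steps 3 to 8, from compound 4); steps 1 and 2 are a two-step side branch that joins at step 6.

Steps most likely to fail

Step 7 (bears the label for a new method). What may go wrong: the carbenoid is captured by the ester ether oxygen and an acyl shift follows, or the ylide does not collapse to the epoxide, so that ring C is not formed. Fallback with known chemistry, setting out from 9 and coming back at 15: Rh2(OAc)4-catalysed O–H insertion of 9 into an excess of acid 2 in CH2Cl2 should give the α-aroyloxy ketone 2-[2,6-bis(tert-butyldimethylsilyloxy)-4-methoxy-3,5-bis(3-methylbut-2-enyl)phenyl]-2-oxoethyl 3-acetoxy-4-methoxybenzoate F1. Bu4NF buffered with AcOH in THF should then free both phenols to give 2-[2,6-dihydroxy-4-methoxy-3,5-bis(3-methylbut-2-enyl)phenyl]-2-oxoethyl 3-acetoxy-4-methoxybenzoate F2. K2CO3 in DMF at 60 °C should bring about the base-mediated acyl migration of Baker–Venkataraman type and the cyclodehydration by which 2-hydroxy-ω-aroyloxyacetophenones are converted into flavonols; MeOH added at the end cleaves the aryl acetate and delivers 15.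

Step 3. What may go wrong: O-alkylation and geminal over-alkylation with loss of aromaticity compete with the second C-alkylation, so the symmetrical product is formed in small amount. Fallback, setting out from 4 and coming back at 6: Williamson O-prenylation of both phenols with 5 and K2CO3 in DMF at 60 °C should give 1-[4-methoxy-2,6-bis(3-methylbut-2-enyloxy)phenyl]ethanone F3. Acidic Montmorillonite K10 clay in CH2Cl2 at 0 °C should then move each prenyl group from oxygen to carbon (clay-promoted O-to-C prenyl migration), and because the ortho and para termini of both ethers are C3 and C5, either migration mode leads to 6.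

Step 5. What may go wrong: a silyl group migrates from a phenolic oxygen to the enolate oxygen, or the crowded enolate is not fully C-trifluoroacetylated, leaving ketone that cannot accept the diazo group. Fallback without an enolate, setting out from 7 and coming back at 9: condensation with N,N-dimethylformamide dimethyl acetal in toluene at 100 °C should give the enaminone (E)-1-[2,6-bis(tert-butyldimethylsilyloxy)-4-methoxy-3,5-bis(3-methylbut-2-enyl)phenyl]-3-(dimethylamino)prop-2-en-1-one F4. Treatment with 4-acetamidobenzenesulfonyl azide in MeCN at rt should then effect the base-free diazo transfer known for enaminones (cycloaddition, then loss of the N-sulfonylformamidine) to give 9.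

Further compounds
F1 | step 7 | 2-[2,6-bis(tert-butyldimethylsilyloxy)-4-methoxy-3,5-bis(3-methylbut-2-enyl)phenyl]-2-oxoethyl 3-acetoxy-4-methoxybenzoate | COc1ccc(C(=O)OCC(=O)c2c(O[Si](C)(C)C(C)(C)C)c(CC=C(C)C)c(OC)c(CC=C(C)C)c2O[Si](C)(C)C(C)(C)C)cc1OC(C)=O
F2 | step 7 | 2-[2,6-dihydroxy-4-methoxy-3,5-bis(3-methylbut-2-enyl)phenyl]-2-oxoethyl 3-acetoxy-4-methoxybenzoate | COc1ccc(C(=O)OCC(=O)c2c(O)c(CC=C(C)C)c(OC)c(CC=C(C)C)c2O)cc1OC(C)=O
F3 | step 3 | 1-[4-methoxy-2,6-bis(3-methylbut-2-enyloxy)phenyl]ethanone | CC(=O)c1c(OCC=C(C)C)cc(OC)cc1OCC=C(C)C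
F4 | step 5 | (E)-1-[2,6-bis(tert-butyldimethylsilyloxy)-4-methoxy-3,5-bis(3-methylbut-2-enyl)phenyl]-3-(dimethylamino)prop-2-en-1-one | CN(C)/C=C/C(=O)c1c(O[Si](C)(C)C(C)(C)C)c(CC=C(C)C)c(OC)c(CC=C(C)C)c1O[Si](C)(C)C(C)(C)C
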